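## Retrosynthetic overview

1. The target comes from its methyl ester, which is made in one flask from an acyclic chain: a thermally generated acylketene is C-acylated (C4a–C8a, closing the carbocycle C4a–C5–C6–C7–C8–C8a) and the new enol oxygen is O-alkylated (O1–C2, closing the pyranone). Chromene numbering is used: O1, C2, C3, C4, C4a, C5–C8, C8a.
2. Enabling feature: C4a is the central carbon of the tricarbonyl array C4(=O)/C5(–O)/C8a(–O), so C4a–C8a is a polyketide Claisen bond, and the enol oxygen it creates on C8a lies 1,5 to C2. C5–O is held as NMe2 (from an ynone), so only O1 can close on C2.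
3. The chain is joined from three blocks. The quaternary cyanoester (C6) carries the cyclobutane of (−)-verbenone (α-pinene skeleton) and gets its prenyl group by asymmetric phase-transfer alkylation. The anti-3-silyloxy-2-methylbutanoyl Weinreb amide (C2/C3) comes from ethyl (S)-3-hydroxybutanoate. Mono-tert-butyl (R)-3-phenylglutarate (benzylic centre, C8, C8a) comes from desymmetrised 3-phenylglutaric anhydride.
4. Ring order: cyclobutane (chiral pool) → carbocycle → pyranone, the last two in the key step.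

Key step: step 22

Remark: the triketone compounds are drawn as one enol tautomer (C4 enol, C5 and C7 ketones); all tautomers are the same compound.
Remark: the sense of induction in step 15 is assigned by analogy within the catalyst class and is not certain. The commercial antipode (quinine) gives the other sense. In step 6 the face is chosen by the enantiomer of the ammonium salt (both are commercial); the two possible products are diastereomers and are separable.

## Route

Step 1
Reactants: 1 (1S,5S)-(−)-verbenone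
Product: 2 (1S,3R)-3-acetyl-2,2-dimethylcyclobutane-1-carboxylic acid
Conditions: RuCl3·xH2O (cat.), NaIO4, CCl4/MeCN/H2O, rt
Reagents that add atoms: sodium periodate, [Na+].[O-]I(=O)(=O)=O; water, O
Why: Ruthenium tetroxide cleavage of the enone C=C with loss of the α-keto acid carbon as CO2; both cyclobutane stereocentres and their cis relationship are inherited from the bicycle.

Step 2
Reactants: 2 (1S,3R)-3-acetyl-2,2-dimethylcyclobutane-1-carboxylic acid
Product: 3 (1S,3S)-2,2-dimethyl-3-(prop-1-en-2-yl)cyclobutane-1-carboxylic acid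
Conditions: Ph3PCH3Br, KOt-Bu (excess), THF, 0 °C → rt; dilute HCl work-up
Reagents that add atoms: methyltriphenylphosphonium bromide, C[P+](c1ccccc1)(c1ccccc1)c1ccccc1.[Br-]
Why: Wittig methylenation of the methyl ketone while the acid is masked as its potassium carboxylate; low temperature limits epimerisation at the ketone α-carbon.

Step 3
Reactants: 3 (1S,3S)-2,2-dimethyl-3-(prop-1-en-2-yl)cyclobutane-1-carboxylic acid
Product: 4 [(1S,3S)-2,2-dimethyl-3-(prop-1-en-2-yl)cyclobutyl]methanol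
Conditions: LiAlH4, Et2O, 0 °C → rt
Reagents that add atoms: none
Why: Hydride reduction of the carboxylic acid to the primary alcohol; the isolated 1,1-disubstituted alkene is inert.

Step 4
Reactants: 4 [(1S,3S)-2,2-dimethyl-3-(prop-1-en-2-yl)cyclobutyl]methanol
Product: 5 (1S,3S)-1-(iodomethyl)-2,2-dimethyl-3-(prop-1-en-2-yl)cyclobutane
Conditions: I2, PPh3, imidazole, CH2Cl2, 0 °C → rt
Reagents that add atoms: iodine, II
Why: Appel-type (Garegg–Samuelsson) iodination of a primary alcohol by SN2 at CH2, so no stereocentre is involved.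

Step 5
Reactants: 5 (1S,3S)-1-(iodomethyl)-2,2-dimethyl-3-(prop-1-en-2-yl)cyclobutane; 6 tert-butyl cyanoacetate (3 equiv)
Product: 7 tert-butyl 2-cyano-3-[(1R,3S)-2,2-dimethyl-3-(prop-1-en-2-yl)cyclobutyl]propanoate (both C-2 epimers)
Conditions: K2CO3, DMF, 60 °C
Reagents that add atoms: none
Why: SN2 C-alkylation of the cyanoacetate anion by the primary iodide, with excess nucleophile to suppress dialkylation; the new C-2 centre is left unassigned because it is re-formed in step 6.

Step 6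
Reactants: 7 tert-butyl 2-cyano-3-[(1R,3S)-2,2-dimethyl-3-(prop-1-en-2-yl)cyclobutyl]propanoate; 8 prenyl bromide
Product: 9 tert-butyl (2S)-2-cyano-2-{[(1R,3S)-2,2-dimethyl-3-(prop-1-en-2-yl)cyclobutyl]methyl}-5-methylhex-4-enoate
Conditions: 4,4-dibutyl-2,6-bis(3,4,5-trifluorophenyl)-4,5-dihydro-3H-dinaphtho[2,1-c:1',2'-e]azepinium bromide (2 mol%, the enantiomer that delivers (2S)-9), Cs2CO3, toluene, −20 °C
Reagents that add atoms: none
Why: Asymmetric phase-transfer alkylation of an α-alkyl cyanoacetate, in which the chiral binaphthyl ammonium ion pair shields one enolate face and sets the quaternary centre (the future C6); the minor C-2 epimer is a diastereomer and should be removable by chromatography.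

Step 7
Reactants: 9 tert-butyl (2S)-2-cyano-2-{[(1R,3S)-2,2-dimethyl-3-(prop-1-en-2-yl)cyclobutyl]methyl}-5-methylhex-4-enoate
Product: 10 tert-butyl (2S)-2-{[(1R,3S)-2,2-dimethyl-3-(prop-1-en-2-yl)cyclobutyl]methyl}-2-formyl-5-methylhex-4-enoate
Conditions: i-Bu2AlH (1.2 equiv), CH2Cl2, −78 → −40 °C; aq. potassium sodium tartrate, then dilute AcOH
Reagents that add atoms: water, O
Why: Partial reduction of the nitrile to the N-aluminoimine and hydrolysis to the aldehyde; the hindered tert-butyl ester is reduced much more slowly and the quaternary centre cannot epimerise.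

Step 8
Reactants: 10 tert-butyl (2S)-2-{[(1R,3S)-2,2-dimethyl-3-(prop-1-en-2-yl)cyclobutyl]methyl}-2-formyl-5-methylhex-4-enoate
Product: 11 tert-butyl (2S)-2-{[(1R,3S)-2,2-dimethyl-3-(prop-1-en-2-yl)cyclobutyl]methyl}-2-ethynyl-5-methylhex-4-enoate
Conditions: Me3SiCHN2, n-BuLi, THF, −78 °C; then 10, −78 °C → rt
Reagents that add atoms: trimethylsilyldiazomethane, C[Si](C)(C)C=[N+]=[N-]
Why: Colvin homologation (addition, Peterson elimination, 1,2-hydride shift of the alkylidene carbene) of a non-enolisable aldehyde under aprotic conditions, which avoids the alkoxide-induced deformylation of an α-formyl ester.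

Step 9
Reactants: 12 ethyl (3S)-3-hydroxybutanoate
Product: 13 ethyl (2S,3S)-3-hydroxy-2-methylbutanoate
Conditions: LiN(i-Pr)2 (2.2 equiv), THF, −50 → −20 °C; MeI, DMPU, −78 → 0 °C
Reagents that add atoms: iodomethane, CI
Why: Fráter–Seebach alkylation, in which the chelated alkoxide–enolate dianion is methylated anti to the C-3 substituent and sets the future C3 of the chromene relative to the existing carbinol centre.

Step 10
Reactants: 13 ethyl (2S,3S)-3-hydroxy-2-methylbutanoate
Product: 14 (2S,3S)-3-hydroxy-N-methoxy-N,2-dimethylbutanamide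
Conditions: MeNH(OMe)·HCl, i-PrMgCl, THF, −20 → 0 °C
Reagents that add atoms: N,O-dimethylhydroxylamine hydrochloride, CNOC.Cl
Why: Direct ester-to-Weinreb-amide aminolysis by the magnesium amide; the α-centre is protected from epimerisation by prior alkoxide formation and low temperature.

Step 11
Reactants: 14 (2S,3S)-3-hydroxy-N-methoxy-N,2-dimethylbutanamide
Product: 15 (2S,3S)-3-[(tert-butyldimethylsilyl)oxy]-N-methoxy-N,2-dimethylbutanamide
Conditions: t-BuMe2SiCl, imidazole, DMF, rt
Reagents that add atoms: tert-butyldimethylsilyl chloride, CC(C)(C)[Si](C)(C)Cl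
Why: Standard silylation; the hydroxyl must stay masked until the ynone has been turned into the vinylogous amide, since a free β-hydroxy ynone would close to a dihydropyranone.

Step 12
Reactants: 11 tert-butyl (2S)-2-{[(1R,3S)-2,2-dimethyl-3-(prop-1-en-2-yl)cyclobutyl]methyl}-2-ethynyl-5-methylhex-4-enoate; 15 (2S,3S)-3-[(tert-butyldimethylsilyl)oxy]-N-methoxy-N,2-dimethylbutanamide
Product: 16 tert-butyl (2S,6S,7S)-7-[(tert-butyldimethylsilyl)oxy]-2-{[(1R,3S)-2,2-dimethyl-3-(prop-1-en-2-yl)cyclobutyl]methyl}-6-methyl-2-(3-methylbut-2-en-1-yl)-5-oxooct-3-ynoate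
Conditions: 11, n-BuLi, THF, −78 °C; then 15, −78 → −20 °C; aq. NH4Cl
Reagents that add atoms: none
Why: Weinreb ketone synthesis with a lithium acetylide; the chelated tetrahedral intermediate releases the ynone only on work-up, so the α-methyl centre is not exposed to base as a ketone.

Step 13
Reactants: 16 tert-butyl (2S,6S,7S)-7-[(tert-butyldimethylsilyl)oxy]-2-{[(1R,3S)-2,2-dimethyl-3-(prop-1-en-2-yl)cyclobutyl]methyl}-6-methyl-2-(3-methylbut-2-en-1-yl)-5-oxooct-3-ynoate
Product: 17 tert-butyl (2S,3E,6S,7S)-7-[(tert-butyldimethylsilyl)oxy]-3-(dimethylamino)-2-{[(1R,3S)-2,2-dimethyl-3-(prop-1-en-2-yl)cyclobutyl]methyl}-6-methyl-2-(3-methylbut-2-en-1-yl)-5-oxooct-3-enoate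
Conditions: Me2NH (2 M in THF, 3 equiv), THF, 0 °C → rt; evaporate
Reagents that add atoms: dimethylamine, CNC
Why: Aza-Michael addition of a secondary amine to the ynone β-carbon, which places nitrogen regiospecifically on the future C5 and makes the future C4a a nucleophilic vinylogous amide carbon; the push-pull C=C is drawn E but is configurationally mobile and its geometry is of no consequence.

Step 14
Reactants: 17 tert-butyl (2S,3E,6S,7S)-7-[(tert-butyldimethylsilyl)oxy]-3-(dimethylamino)-2-{[(1R,3S)-2,2-dimethyl-3-(prop-1-en-2-yl)cyclobutyl]methyl}-6-methyl-2-(3-methylbut-2-en-1-yl)-5-oxooct-3-enoate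
Product: 19 (2S,3E,6S,7S)-7-[(tert-butyldimethylsilyl)oxy]-3-(dimethylamino)-2-{[(1R,3S)-2,2-dimethyl-3-(prop-1-en-2-yl)cyclobutyl]methyl}-6-methyl-2-(3-methylbut-2-en-1-yl)-5-oxooct-3-enoic acid, via trimethylsilyl ester 18 (not isolated)
Conditions: Me3SiOSO2CF3, 2,6-lutidine, CH2Cl2, 0 °C → rt; pH 5 buffer
Reagents that add atoms: none
Why: Silyl-triflate-mediated tert-butyl ester cleavage (carbonyl silylation, loss of isobutene) under buffered non-protic conditions that spare the prenyl and isopropenyl alkenes and the silyl ether; the silyl ester is hydrolysed on work-up.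

Step 15
Reactants: 20 3-phenylglutaric anhydride
Product: 21 (3S)-5-methoxy-5-oxo-3-phenylpentanoic acid
Conditions: quinidine (1.1 equiv), MeOH (3 equiv), toluene, −55 °C; dilute HCl wash
Reagents that add atoms: methanol, CO
Why: Cinchona-alkaloid-mediated desymmetrising methanolysis of a prochiral anhydride, in which the alkaloid selects one of the two enantiotopic carbonyl groups and so sets the benzylic centre.

Step 16
Reactants: 21 (3S)-5-methoxy-5-oxo-3-phenylpentanoic acid
Product: 22 1-tert-butyl 5-methyl (3R)-3-phenylpentanedioate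
Conditions: Boc2O, 4-(dimethylamino)pyridine (cat.), t-BuOH, 30 °C
Reagents that add atoms: di-tert-butyl dicarbonate, CC(C)(C)OC(=O)OC(=O)OC(C)(C)C
Why: tert-Butyl esterification through the mixed carbonic anhydride under neutral conditions; the stereocentre is not α to a carbonyl and is unaffected (the descriptor changes only through priorities).

Step 17
Reactants: 22 1-tert-butyl 5-methyl (3R)-3-phenylpentanedioate
Product: 23 (3R)-5-tert-butoxy-5-oxo-3-phenylpentanoic acid
Conditions: LiOH·H2O (1.1 equiv), THF/H2O, 0 °C; HCl to pH 3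
Reagents that add atoms: lithium hydroxide, [Li+].[OH-]
Why: Chemoselective saponification of the methyl ester beside the hindered tert-butyl ester, which places the enolisable tert-butyl ester arm where the ring carbons C8/C8a are needed.

Step 18
Reactants: 19 (2S,3E,6S,7S)-7-[(tert-butyldimethylsilyl)oxy]-3-(dimethylamino)-2-{[(1R,3S)-2,2-dimethyl-3-(prop-1-en-2-yl)cyclobutyl]methyl}-6-methyl-2-(3-methylbut-2-en-1-yl)-5-oxooct-3-enoic acid; 23 (3R)-5-tert-butoxy-5-oxo-3-phenylpentanoic acid (2.2 equiv)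
Product: 25 (3R,6S,7E,10S,11S)-4-(tert-butoxycarbonyl)-11-[(tert-butyldimethylsilyl)oxy]-7-(dimethylamino)-6-{[(1R,3S)-2,2-dimethyl-3-(prop-1-en-2-yl)cyclobutyl]methyl}-10-methyl-6-(3-methylbut-2-en-1-yl)-5,9-dioxo-3-phenyldodec-7-enoic acid (both C-4 epimers), via acyl imidazolide 24 (not isolated)
Conditions: 19, 1,1'-carbonyldiimidazole, THF, rt; separately 23, LiN(i-Pr)2 (4.5 equiv), THF, −78 °C; combine, −78 → −20 °C; cold 0.5 M HCl
Reagents that add atoms: none
Why: Crossed Claisen condensation in which the carboxylate–ester-enolate dianion of 23 (enolisation only α to the ester) is C-acylated by the non-enolisable acyl imidazolide and the extra dianion absorbs the acidic proton of the β-keto ester; the C-4 centre is of no consequence because it becomes sp2 in step 22.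

Step 19
Reactants: 25 (3R,6S,7E,10S,11S)-4-(tert-butoxycarbonyl)-11-[(tert-butyldimethylsilyl)oxy]-7-(dimethylamino)-6-{[(1R,3S)-2,2-dimethyl-3-(prop-1-en-2-yl)cyclobutyl]methyl}-10-methyl-6-(3-methylbut-2-en-1-yl)-5,9-dioxo-3-phenyldodec-7-enoic acid
Product: 26 methyl (3R,6S,7E,10S,11S)-4-(tert-butoxycarbonyl)-11-[(tert-butyldimethylsilyl)oxy]-7-(dimethylamino)-6-{[(1R,3S)-2,2-dimethyl-3-(prop-1-en-2-yl)cyclobutyl]methyl}-10-methyl-6-(3-methylbut-2-en-1-yl)-5,9-dioxo-3-phenyldodec-7-enoate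
Conditions: Me3SiCHN2, toluene/MeOH, 0 °C
Reagents that add atoms: trimethylsilyldiazomethane, C[Si](C)(C)C=[N+]=[N-]
Why: Chemoselective methylation of the carboxylic acid (the α-substituted β-keto ester is little enolised), so the side-chain acid cannot trap the ketene or the sulfonylating agent later.

Step 20
Reactants: 26 methyl (3R,6S,7E,10S,11S)-4-(tert-butoxycarbonyl)-11-[(tert-butyldimethylsilyl)oxy]-7-(dimethylamino)-6-{[(1R,3S)-2,2-dimethyl-3-(prop-1-en-2-yl)cyclobutyl]methyl}-10-methyl-6-(3-methylbut-2-en-1-yl)-5,9-dioxo-3-phenyldodec-7-enoate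
Product: 27 methyl (3R,6S,7E,10S,11S)-4-(tert-butoxycarbonyl)-7-(dimethylamino)-6-{[(1R,3S)-2,2-dimethyl-3-(prop-1-en-2-yl)cyclobutyl]methyl}-11-hydroxy-10-methyl-6-(3-methylbut-2-en-1-yl)-5,9-dioxo-3-phenyldodec-7-enoate
Conditions: HF·pyridine, pyridine, THF, 0 °C → rt
Reagents that add atoms: none
Why: Buffered fluoride desilylation; attack of the freed hydroxyl on the vinylogous amide carbon is slowed by the adjacent quaternary centre and by the buffer, and the alcohol is carried straight into step 21.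

Step 21
Reactants: 27 methyl (3R,6S,7E,10S,11S)-4-(tert-butoxycarbonyl)-7-(dimethylamino)-6-{[(1R,3S)-2,2-dimethyl-3-(prop-1-en-2-yl)cyclobutyl]methyl}-11-hydroxy-10-methyl-6-(3-methylbut-2-en-1-yl)-5,9-dioxo-3-phenyldodec-7-enoate
Product: 28 methyl (3R,6S,7E,10S,11S)-4-(tert-butoxycarbonyl)-7-(dimethylamino)-6-{[(1R,3S)-2,2-dimethyl-3-(prop-1-en-2-yl)cyclobutyl]methyl}-11-[(methanesulfonyl)oxy]-10-methyl-6-(3-methylbut-2-en-1-yl)-5,9-dioxo-3-phenyldodec-7-enoate
Conditions: (MeSO2)2O, pyridine, CH2Cl2, 0 °C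
Reagents that add atoms: methanesulfonic anhydride, CS(=O)(=O)OS(C)(=O)=O
Why: Mesylation with retention at the carbinol carbon under weakly basic, chloride-free conditions; elimination is slow because the adjacent C–H is α to a vinylogous amide carbonyl and not to a simple ketone.

Step 22
Reactants: 28 methyl (3R,6S,7E,10S,11S)-4-(tert-butoxycarbonyl)-7-(dimethylamino)-6-{[(1R,3S)-2,2-dimethyl-3-(prop-1-en-2-yl)cyclobutyl]methyl}-11-[(methanesulfonyl)oxy]-10-methyl-6-(3-methylbut-2-en-1-yl)-5,9-dioxo-3-phenyldodec-7-enoate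
Product: 31 methyl (3S)-3-[(2R,3S,6R)-6-{[(1R,3S)-2,2-dimethyl-3-(prop-1-en-2-yl)cyclobutyl]methyl}-4-hydroxy-2,3-dimethyl-6-(3-methylbut-2-en-1-yl)-5,7-dioxo-3,5,6,7-tetrahydro-2H-chromen-8-yl]-3-phenylpropanoate, via acylketene 29 (not isolated), via 5-dimethylamino chromenone 30 (not isolated)
Conditions: 2,6-di-tert-butyl-4-methylpyridine (1.5 equiv), toluene (0.005 M), 110 °C, N2 sweep; then 1 M HCl (aq)/THF, rt
Reagents that add atoms: water, O
Why: Proposed new method: heating the tert-butyl β-keto ester expels tert-butanol to give acylketene 29 (the known retro-ene behaviour of tert-butyl acetoacetates), whose ketene carbon (future C8a) is attacked by the nucleophilic α-carbon (C4a) of the tethered vinylogous amide, the closest known reaction being the intermolecular C-acylation of enamines and enaminones by acylketenes. This closes the carbocycle as a six-membered enol-endo ring with the ketene C=O exocyclic, and the enol(ate) oxygen so formed on C8a then displaces the secondary mesylate at C2 in a 6-exo-tet SN2 closure of the pyranone. C2 is the only new stereocentre and is set by inversion of the (S)-mesylate to (R); C3 is carried unchanged from step 9, so the anti precursor gives the cis-2,3-dimethyl ring. The regioselectivity needed (ring oxygen on C8a, not C5) is secured because C5 bears NMe2 until the acid stage, which hydrolyses the twisted vinylogous amide 30 and brings the C5 oxygen from water. C-acylation through C4a is secured because the amine is tertiary and only this attack gives a six-membered ring, and elimination of the mesylate is disfavoured because C3–H is α to a vinylogous amide carbonyl and the only base is the hindered pyridine. High dilution suppresses ketene dimerisation, and the prenyl and isopropenyl alkenes are far weaker π-nucleophiles than the enaminone.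

Step 23
Reactants: 31 methyl (3S)-3-[(2R,3S,6R)-6-{[(1R,3S)-2,2-dimethyl-3-(prop-1-en-2-yl)cyclobutyl]methyl}-4-hydroxy-2,3-dimethyl-6-(3-methylbut-2-en-1-yl)-5,7-dioxo-3,5,6,7-tetrahydro-2H-chromen-8-yl]-3-phenylpropanoate
Product: 32 (3S)-3-[(2R,3S,6R)-6-{[(1R,3S)-2,2-dimethyl-3-(prop-1-en-2-yl)cyclobutyl]methyl}-4-hydroxy-2,3-dimethyl-6-(3-methylbut-2-en-1-yl)-5,7-dioxo-3,5,6,7-tetrahydro-2H-chromen-8-yl]-3-phenylpropanoic acid (CNP0328119.1)
Conditions: LiOH (3 equiv), THF/H2O, 0 °C; 1 M HCl to pH 3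
Reagents that add atoms: lithium hydroxide, [Li+].[OH-]
Why: Saponification of the unhindered methyl ester; the triketone is present as its delocalised enolate, which protects C3 from epimerisation, the pyranone from retro-oxa-Michael opening and the C5/C7 carbonyls from retro-Claisen attack.

## Compound list

1 | (1S,5S)-(−)-verbenone | CC1=CC(=O)[C@H]2C[C@@H]1C2(C)C | starting material
2 | (1S,3R)-3-acetyl-2,2-dimethylcyclobutane-1-carboxylic acid | CC(=O)[C@@H]1C[C@H](C(=O)O)C1(C)C | intermediate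
3 | (1S,3S)-2,2-dimethyl-3-(prop-1-en-2-yl)cyclobutane-1-carboxylic acid | C=C(C)[C@@H]1C[C@H](C(=O)O)C1(C)C | intermediate
4 | [(1S,3S)-2,2-dimethyl-3-(prop-1-en-2-yl)cyclobutyl]methanol | C=C(C)[C@@H]1C[C@H](CO)C1(C)C | intermediate
5 | (1S,3S)-1-(iodomethyl)-2,2-dimethyl-3-(prop-1-en-2-yl)cyclobutane | C=C(C)[C@@H]1C[C@H](CI)C1(C)C | intermediate
6 | tert-butyl cyanoacetate | CC(C)(C)OC(=O)CC#N | starting material
7 | tert-butyl 2-cyano-3-[(1R,3S)-2,2-dimethyl-3-(prop-1-en-2-yl)cyclobutyl]propanoate (C-2 epimers) | C=C(C)[C@@H]1C[C@H](CC(C#N)C(=O)OC(C)(C)C)C1(C)C | intermediate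
8 | prenyl bromide (1-bromo-3-methylbut-2-ene) | CC(C)=CCBr | starting material
9 | tert-butyl (2S)-2-cyano-2-{[(1R,3S)-2,2-dimethyl-3-(prop-1-en-2-yl)cyclobutyl]methyl}-5-methylhex-4-enoate | C=C(C)[C@@H]1C[C@H](C[C@@](CC=C(C)C)(C#N)C(=O)OC(C)(C)C)C1(C)C | intermediate
10 | tert-butyl (2S)-2-{[(1R,3S)-2,2-dimethyl-3-(prop-1-en-2-yl)cyclobutyl]methyl}-2-formyl-5-methylhex-4-enoate | C=C(C)[C@@H]1C[C@H](C[C@@](CC=C(C)C)(C=O)C(=O)OC(C)(C)C)C1(C)C | intermediate
11 | tert-butyl (2S)-2-{[(1R,3S)-2,2-dimethyl-3-(prop-1-en-2-yl)cyclobutyl]methyl}-2-ethynyl-5-methylhex-4-enoate | C=C(C)[C@@H]1C[C@H](C[C@@](CC=C(C)C)(C#C)C(=O)OC(C)(C)C)C1(C)C | intermediate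
12 | ethyl (3S)-3-hydroxybutanoate | CCOC(=O)C[C@H](C)O | starting material
13 | ethyl (2S,3S)-3-hydroxy-2-methylbutanoate | CCOC(=O)[C@@H](C)[C@H](C)O | intermediate
14 | (2S,3S)-3-hydroxy-N-methoxy-N,2-dimethylbutanamide | CON(C)C(=O)[C@@H](C)[C@H](C)O | intermediate
15 | (2S,3S)-3-[(tert-butyldimethylsilyl)oxy]-N-methoxy-N,2-dimethylbutanamide | CON(C)C(=O)[C@@H](C)[C@H](C)O[Si](C)(C)C(C)(C)C | intermediate
16 | ynone: tert-butyl (2S,6S,7S)-7-[(tert-butyldimethylsilyl)oxy]-2-{[(1R,3S)-2,2-dimethyl-3-(prop-1-en-2-yl)cyclobutyl]methyl}-6-methyl-2-(3-methylbut-2-en-1-yl)-5-oxooct-3-ynoate | C=C(C)[C@@H]1C[C@H](C[C@@](CC=C(C)C)(C#CC(=O)[C@@H](C)[C@H](C)O[Si](C)(C)C(C)(C)C)C(=O)OC(C)(C)C)C1(C)C | intermediate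
17 | vinylogous amide: tert-butyl (2S,3E,6S,7S)-7-[(tert-butyldimethylsilyl)oxy]-3-(dimethylamino)-2-{[(1R,3S)-2,2-dimethyl-3-(prop-1-en-2-yl)cyclobutyl]methyl}-6-methyl-2-(3-methylbut-2-en-1-yl)-5-oxooct-3-enoate | C=C(C)[C@@H]1C[C@H](C[C@@](CC=C(C)C)(/C(N(C)C)=C\C(=O)[C@@H](C)[C@H](C)O[Si](C)(C)C(C)(C)C)C(=O)OC(C)(C)C)C1(C)C | intermediate
18 | trimethylsilyl ester of acid 19 | C=C(C)[C@@H]1C[C@H](C[C@@](CC=C(C)C)(/C(N(C)C)=C\C(=O)[C@@H](C)[C@H](C)O[Si](C)(C)C(C)(C)C)C(=O)O[Si](C)(C)C)C1(C)C | intermediate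
19 | (2S,3E,6S,7S)-7-[(tert-butyldimethylsilyl)oxy]-3-(dimethylamino)-2-{[(1R,3S)-2,2-dimethyl-3-(prop-1-en-2-yl)cyclobutyl]methyl}-6-methyl-2-(3-methylbut-2-en-1-yl)-5-oxooct-3-enoic acid | C=C(C)[C@@H]1C[C@H](C[C@@](CC=C(C)C)(/C(N(C)C)=C\C(=O)[C@@H](C)[C@H](C)O[Si](C)(C)C(C)(C)C)C(=O)O)C1(C)C | intermediate
20 | 3-phenylglutaric anhydride (4-phenyloxane-2,6-dione) | O=C1CC(c2ccccc2)CC(=O)O1 | starting material
21 | (3S)-5-methoxy-5-oxo-3-phenylpentanoic acid | COC(=O)C[C@H](CC(=O)O)c1ccccc1 | intermediate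
22 | 1-tert-butyl 5-methyl (3R)-3-phenylpentanedioate | CC(C)(C)OC(=O)C[C@@H](CC(=O)OC)c1ccccc1 | intermediate
23 | (3R)-5-tert-butoxy-5-oxo-3-phenylpentanoic acid | CC(C)(C)OC(=O)C[C@@H](CC(=O)O)c1ccccc1 | intermediate
24 | acyl imidazolide of acid 19 | C=C(C)[C@@H]1C[C@H](C[C@@](CC=C(C)C)(/C(N(C)C)=C\C(=O)[C@@H](C)[C@H](C)O[Si](C)(C)C(C)(C)C)C(=O)n2ccnc2)C1(C)C | intermediate
25 | (3R,6S,7E,10S,11S)-4-(tert-butoxycarbonyl)-11-[(tert-butyldimethylsilyl)oxy]-7-(dimethylamino)-6-{[(1R,3S)-2,2-dimethyl-3-(prop-1-en-2-yl)cyclobutyl]methyl}-10-methyl-6-(3-methylbut-2-en-1-yl)-5,9-dioxo-3-phenyldodec-7-enoic acid (C-4 epimers) | C=C(C)[C@@H]1C[C@H](C[C@@](CC=C(C)C)(/C(N(C)C)=C\C(=O)[C@@H](C)[C@H](C)O[Si](C)(C)C(C)(C)C)C(=O)C(C(=O)OC(C)(C)C)[C@@H](CC(=O)O)c2ccccc2)C1(C)C | intermediate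
26 | methyl ester of 25 | C=C(C)[C@@H]1C[C@H](C[C@@](CC=C(C)C)(/C(N(C)C)=C\C(=O)[C@@H](C)[C@H](C)O[Si](C)(C)C(C)(C)C)C(=O)C(C(=O)OC(C)(C)C)[C@@H](CC(=O)OC)c2ccccc2)C1(C)C | intermediate
27 | (11S)-alcohol from 26 | C=C(C)[C@@H]1C[C@H](C[C@@](CC=C(C)C)(/C(N(C)C)=C\C(=O)[C@@H](C)[C@H](C)O)C(=O)C(C(=O)OC(C)(C)C)[C@@H](CC(=O)OC)c2ccccc2)C1(C)C | intermediate
28 | (11S)-methanesulfonate of 27 | C=C(C)[C@@H]1C[C@H](C[C@@](CC=C(C)C)(/C(N(C)C)=C\C(=O)[C@@H](C)[C@H](C)OS(C)(=O)=O)C(=O)C(C(=O)OC(C)(C)C)[C@@H](CC(=O)OC)c2ccccc2)C1(C)C | intermediate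
29 | acylketene: methyl (3S,6S,7E,10S,11S)-7-(dimethylamino)-6-{[(1R,3S)-2,2-dimethyl-3-(prop-1-en-2-yl)cyclobutyl]methyl}-11-[(methanesulfonyl)oxy]-10-methyl-6-(3-methylbut-2-en-1-yl)-5,9-dioxo-4-(oxomethylidene)-3-phenyldodec-7-enoate | C=C(C)[C@@H]1C[C@H](C[C@@](CC=C(C)C)(/C(N(C)C)=C\C(=O)[C@@H](C)[C@H](C)OS(C)(=O)=O)C(=O)C(=C=O)[C@@H](CC(=O)OC)c2ccccc2)C1(C)C | intermediate
30 | methyl (3S)-3-[(2R,3S,6S)-5-(dimethylamino)-6-{[(1R,3S)-2,2-dimethyl-3-(prop-1-en-2-yl)cyclobutyl]methyl}-2,3-dimethyl-6-(3-methylbut-2-en-1-yl)-4,7-dioxo-3,4,6,7-tetrahydro-2H-chromen-8-yl]-3-phenylpropanoate | C=C(C)[C@@H]1C[C@H](C[C@@]2(CC=C(C)C)C(N(C)C)=C3C(=O)[C@@H](C)[C@@H](C)OC3=C([C@@H](CC(=O)OC)c3ccccc3)C2=O)C1(C)C | intermediate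
31 | methyl (3S)-3-[(2R,3S,6R)-6-{[(1R,3S)-2,2-dimethyl-3-(prop-1-en-2-yl)cyclobutyl]methyl}-4-hydroxy-2,3-dimethyl-6-(3-methylbut-2-en-1-yl)-5,7-dioxo-3,5,6,7-tetrahydro-2H-chromen-8-yl]-3-phenylpropanoate | C=C(C)[C@@H]1C[C@H](C[C@@]2(CC=C(C)C)C(=O)C3=C(O)[C@@H](C)[C@@H](C)OC3=C([C@@H](CC(=O)OC)c3ccccc3)C2=O)C1(C)C | intermediate
32 | (3S)-3-[(2R,3S,6R)-6-{[(1R,3S)-2,2-dimethyl-3-(prop-1-en-2-yl)cyclobutyl]methyl}-4-hydroxy-2,3-dimethyl-6-(3-methylbut-2-en-1-yl)-5,7-dioxo-3,5,6,7-tetrahydro-2H-chromen-8-yl]-3-phenylpropanoic acid | C=C(C)[C@@H]1C[C@H](C[C@@]2(CC=C(C)C)C(=O)C3=C(O)[C@@H](C)[C@@H](C)OC3=C([C@@H](CC(=O)O)c3ccccc3)C2=O)C1(C)C | target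

## Step count and risks

Total step count: 23. Longest linear sequence: 17 (steps 1–8, 12–14, 18–23).

Steps most likely to fail:

1. Step 22 (Proposed new method). The ketene may be consumed by dimerisation or by the alkenes before the vinylogous amide carbon reaches it; the mesylate may be lost by elimination before ring closure, which would erode C2/C3; the crowded vinylogous amide may resist hydrolysis. The fallback separates the two bond formations and uses known reactions, at the price of a regioisomer separation. It sets out from 26 and comes back at 31. Mild aqueous acid (0.5 M HCl, THF, 0 °C) should hydrolyse the vinylogous amide of 26 to the silyl-protected β-diketone F1. A base-mediated Claisen (Dieckmann-type) cyclisation of the polyketo ester (NaOMe, MeOH) should then close the carbocycle to the 2-acylcyclohexane-1,3,5-trione F2. HF·pyridine should free the secondary alcohol F3. An intramolecular Mitsunobu etherification (PPh3, diisopropyl azodicarboxylate, toluene) should close the pyranone with inversion at C2 to give 31 together with its C5–O regioisomer, which would be separated by chromatography.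

2. Step 6. Facial selectivity in the phase-transfer prenylation may be poor because the α-substituent is bulky and the existing stereocentres are remote. The fallback replaces catalyst control by separation. It sets out from 7 and comes back at 9. Prenylation under achiral conditions (K2CO3, DMF, prenyl bromide) should give 9 together with its (2R)-epimer F4; these are diastereomers because of the cyclobutane centres and would be separated by chromatography or preparative HPLC.

3. Step 18. C-acylation of the glutarate dianion by the hindered acyl imidazolide may be slow, with proton transfer or O-acylation taking over. The fallback builds the β-keto ester first and sets the benzylic centre by catalysis. It sets out from 19 (through 24) and comes back at 25. Treating 24 with magnesium bis(mono-tert-butyl malonate) (Masamune–Brooks) should give the unsubstituted β-keto tert-butyl ester F5. Iminium-catalysed Michael addition of F5 to cinnamaldehyde, with the enantiomer of diphenylprolinol trimethylsilyl ether that gives the required benzylic configuration, should give the aldehyde F6. Pinnick oxidation (NaClO2, NaH2PO4, 2-methylbut-2-ene) should then give 25.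

Further compounds
F1 | step 22 | β-diketone: methyl (3R,6S,10S,11S)-4-(tert-butoxycarbonyl)-11-[(tert-butyldimethylsilyl)oxy]-6-{[(1R,3S)-2,2-dimethyl-3-(prop-1-en-2-yl)cyclobutyl]methyl}-10-methyl-6-(3-methylbut-2-en-1-yl)-5,7,9-trioxo-3-phenyldodecanoate | C=C(C)[C@@H]1C[C@H](C[C@@](CC=C(C)C)(C(=O)CC(=O)[C@@H](C)[C@H](C)O[Si](C)(C)C(C)(C)C)C(=O)C(C(=O)OC(C)(C)C)[C@@H](CC(=O)OC)c2ccccc2)C1(C)C
F2 | step 22 | 2-acylcyclohexane-1,3,5-trione with the silyl-protected (2S,3S)-3-hydroxy-2-methylbutanoyl group (one enol tautomer) | C=C(C)[C@@H]1C[C@H](C[C@@]2(CC=C(C)C)C(=O)C(=C(O)[C@@H](C)[C@H](C)O[Si](C)(C)C(C)(C)C)C(O)=C([C@@H](CC(=O)OC)c3ccccc3)C2=O)C1(C)C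
F3 | step 22 | free secondary alcohol of F2 | C=C(C)[C@@H]1C[C@H](C[C@@]2(CC=C(C)C)C(=O)C(=C(O)[C@@H](C)[C@H](C)O)C(O)=C([C@@H](CC(=O)OC)c3ccccc3)C2=O)C1(C)C
F4 | step 6 | tert-butyl (2R)-2-cyano-2-{[(1R,3S)-2,2-dimethyl-3-(prop-1-en-2-yl)cyclobutyl]methyl}-5-methylhex-4-enoate | C=C(C)[C@@H]1C[C@H](C[C@](CC=C(C)C)(C#N)C(=O)OC(C)(C)C)C1(C)C
F5 | step 18 | β-keto tert-butyl ester lacking the benzylic side chain | C=C(C)[C@@H]1C[C@H](C[C@@](CC=C(C)C)(/C(N(C)C)=C\C(=O)[C@@H](C)[C@H](C)O[Si](C)(C)C(C)(C)C)C(=O)CC(=O)OC(C)(C)C)C1(C)C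
F6 | step 18 | Michael adduct aldehyde (aldehyde in place of the acid of 25) | C=C(C)[C@@H]1C[C@H](C[C@@](CC=C(C)C)(/C(N(C)C)=C\C(=O)[C@@H](C)[C@H](C)O[Si](C)(C)C(C)(C)C)C(=O)C(C(=O)OC(C)(C)C)[C@@H](CC=O)c2ccccc2)C1(C)C
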